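## Analysis of the target

The target (17) is a flavonol: a benzo-fused 4-pyranone (rings A and C) with a 4-hydroxy-3-methoxyphenyl group (ring B) on C2, hydroxyls on C3 and C5, and a hydrogen sulfate ester on O7. The molecule is flat and has no stereocentre, so the task is one of regiochemistry among four acidic oxygens (O3, O5, O7, O4') and of handling the sulfate. The aryl hydrogen sulfate is the sensitive group. It is a strong acid that hydrolyses in its own acidity and tolerates neither acidic nor strongly nucleophilic steps, so it must come late and travel as a salt. The free 3-hydroxy-4-pyranone and the guaiacyl phenol are easily oxidised in base. The 5-OH is chelated to the C4 carbonyl and is sluggish, but O3 and O4' still have to be kept apart from O7 by protecting groups. The strategy rests on ring A. C5, C7 and C8a carry oxygen in a 1,3,5 pattern, and the C7 oxygen is the middle one of the three carbonyl oxygens of the polyketide chain C4a–C8a–C8–C7–C6–C5 that nature folds onto a cinnamoyl starter. A 4-alkoxy-6-methyl-2-pyrone holds this chain as a lactone, with the future O7 as an ether oxygen and the future O5 and O1 as the two lactone oxygens. Opening the lactone and closing C4a–C5 by Claisen acylation therefore builds ring A with O7 already set apart, while ring B, C2, C3 with its oxygen and C4 arrive on the acyl group.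

## Retrosynthetic reasoning

**17 from 15 (through 16).** The last disconnection cuts the two O–CH2Ph bonds at O3 and O4'. Hydrogenolysis is the one deprotection that is neutral and non-nucleophilic enough for an aryl sulfate, and it removes both groups in one operation. The sulfate passes through it as the sodium salt 15, emerges as 16, and is protonated to 17 only at the very end.

**15 from 14.** Cutting the S–O7 bond leads to the phenol 14. In 14, O3 and O4' are capped and the 5-OH is tied to the C4 carbonyl by a hydrogen bond, so the forward sulfation finds a single free, acidic hydroxyl.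

**14 from 13.** The O7–CH2Ar bond of a 4-methoxybenzyl ether is cut. This group is what the key step needs on the pyrone oxygen, and it must leave without touching the two benzyl ethers. Acidolysis is chosen over oxidative removal. O7 of a chromone is a vinylogous ester oxygen: it supports a benzylic cation poorly, which slows hydride abstraction, but it is a good leaving group once protonated.

**13 from 12.** Ring C is opened at O1–C2, giving the 2',6'-dihydroxychalcone 12 with O3 present as an α-benzyloxy group. Cutting here, and not at C2–C3 or C3–C4, keeps ring B, C2, C3–O and C4 together as one acyl unit and avoids any later oxidation at C3. The two ortho hydroxyls of 12 are equivalent, so the forward oxidative cyclisation has no regiochemical choice to make.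

**12 from 10 (through 11).** Ring A is taken apart at the C4a–C5 bond (equivalent to C4a–C8a). This is the bond a Claisen acylation forms when the C4a methylene, flanked by two ketones, attacks an ester at the end of the chain C8a–C8–C7–C6–C5. That chain, with its ester tied back as a lactone and its C7 oxygen as an enol ether, is the 4-alkoxy-2-pyrone 10. The forward step must open the lactone with a magnesium alkoxide to the diketo ester 11 and fold 11 by C-acylation, not by aldol condensation or closure through oxygen. The gain is that a trioxygenated benzene ring is replaced by a purchased pyrone, and O7 differs from O5 and O1 from the outset.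

**10 from 3 and 7 (through 8 and 9).** The bond between the exocyclic methylene (future C4a) and the ketone carbon (future C4) is cut. Pyrone 3 is deprotonated at its 6-methyl group to the carbanion 9, which is acylated by acid 7 activated as imidazolide 8. The cut joins two fragments of similar size and uses the one acidic position of 3.

**7 from 4 and 5 (through 6).** The C=C bond (future C2=C3) is cut into aldehyde 4 and alkoxyacetate 5, joined forward by a condensation that passes through ester 6. The benzyl ether of 5 becomes the O3 benzyl ether and that of 4 the O4' benzyl ether. The Z geometry has no lasting consequence, because the double bond ends inside ring C.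

**3 from 1 and 2.** The O–CH2 bond is cut; the forward reaction is O-alkylation of the acidic 4-hydroxyl of 1 with 2.

## Alternatives that were turned down

**Alternative 1:** Ring C is cut at C3–C4 and O1–C2, giving the symmetrical aldehyde A1 (4-formyl-3,5-dihydroxyphenyl neopentyl sulfate) and the aryl siloxyalkyne A2.
- **Key step:** with [Cp*RhCl2]2 and Cu(OAc)2 as oxidant, an ortho hydroxyl directs rhodium into the aldehyde C–H bond. The acyl–rhodium species inserts A2 and C–O bond formation closes the pyranone to A3, the flavonol with O3 and O4' silylated and O7 as the neopentyl sulfate diester.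
- **For:** one step makes ring C with O3 in place from two fragments. A1 is symmetric, and the sulfate sits on O7 from the start as a neutral diester, so no late sulfation selectivity arises. On convergence and step count this plan is stronger than the chosen one.
- **Against:** A2 is a ketene equivalent whose oxygen-bearing carbon is electrophilic, so the free phenols of A1 and acetate from the oxidant can add to it. Insertion must place the siloxy carbon next to the acyl carbon, a regiochemistry not established for heteroatom-substituted alkynes in this annulation. Decarbonylation of the electron-rich acyl–rhodium species is a further exit. Removing the neopentyl group needs a nucleophile with heating, and the silyl groups need fluoride.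
- **Comparison:** the chosen route is longer, but apart from one step it uses classical reagents on stable intermediates from cheap materials, and its uncertain step has a close mechanistic relative.

**Alternative 2:** Ring C is cut at the aryl C–O bond O1–C8a, giving the α-benzyloxy 1,3-diketone A4 with a 2,6-difluoro-4-(methoxymethoxy)phenyl group.
- **Key step:** with K2CO3 in DMF the enolate oxygen displaces one of the two equivalent ortho fluorides, which are activated by the adjacent carbonyl. The product is A5, the 3-benzyloxy-5-fluoroflavone with O7 as a methoxymethyl ether.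
- **For:** intramolecular SNAr of ortho-haloaryl 1,3-diketones is a dependable chromone closure, the difluoro ring removes any regiochemical question, and O7 is distinct. On certainty of the key step this plan is stronger than the chosen one.
- **Against:** C5 leaves the step as C–F. A second SNAr with an oxygen nucleophile is needed, and alkoxide or hydroxide can instead add at C2 and open ring C. Building A4 needs a difluoroarene made by directed metalation and a C-acylation that competes with O-acylation. After the key step, fluoride exchange, acetal removal, sulfation and debenzylation remain, which is a longer endgame.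
- **Comparison:** the chosen strategy delivers all three ring A oxygens at the right oxidation level and protection state directly from the pyrone, with O5 free and chelated. The price is a less certain ring formation.

**Alternative 3:** Ring C is again cut at O1–C2, but closed oxidatively from the ring B side, from the 1,2-dione A6 that already carries the sulfate as its sodium salt.
- **Key step:** anodic two-electron oxidation of the guaiacyl phenol turns the benzylic carbon (future C2) into the electrophilic end of a quinone methide. One of the two equivalent ortho hydroxyls of ring A adds to it, and enolisation gives A7, the sodium salt of the target (the same salt as 16).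
- **For:** no protecting groups, no chemical oxidant, and the salt of the natural product comes directly from the key step. On step economy this plan is the strongest of the four.
- **Against:** A7 contains a 3-hydroxy enol conjugated to the guaiacyl ring and should be oxidised at least as easily as A6, so over-oxidation at the electrode is built in. The enolised 1,2-dione and ring A are further anodic sites, and solvent can capture the quinone methide. All chemistry leading to A6 must be run on an ionic sulfate with free phenols, and the dione is open to base-induced cleavage.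
- **Comparison:** the chosen route is longer but confines the sulfate and the free polyphenol to its last two steps, and every earlier intermediate is neutral and can be chromatographed.

Key step: step 4

Assumption: the target is taken as the free hydrogen sulfate as drawn; it is liberated from its sodium salt only in the last operation and would be stored as that salt. Aldehyde 4, the benzyl ether of vanillin, is taken as purchased.

## Route

Step 1
Reactants: 1 4-hydroxy-6-methyl-2H-pyran-2-one (triacetic acid lactone); 2 4-methoxybenzyl chloride
Product: 3 4-[(4-methoxybenzyl)oxy]-6-methyl-2H-pyran-2-one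
Conditions: K2CO3, Bu4NI (cat.), DMF, 50 °C
Reagents that add atoms: none
Why: Williamson-type O-alkylation of the vinylogous carboxylic acid; the potassium pyronate in a dipolar aprotic solvent should react mainly through the 4-oxygen, giving the conjugated 4-alkoxy-2-pyrone.

Step 2
Reactants: 4 4-(benzyloxy)-3-methoxybenzaldehyde; 5 methyl 2-(benzyloxy)acetate
Product: 7 (2Z)-2-(benzyloxy)-3-[4-(benzyloxy)-3-methoxyphenyl]prop-2-enoic acid, via methyl ester 6 (not isolated)
Conditions: NaOMe, 5 (2.5 equiv), MeOH/THF, 0 °C to reflux; then 2 M NaOH, reflux; cold 1 M HCl to pH 3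
Reagents that add atoms: sodium hydroxide, [Na+].[OH-]
Why: Claisen-type ester–aldehyde condensation with E1cB dehydration, then saponification; addition and elimination are reversible, so the more stable Z acrylate (aryl trans to the carboxyl) is expected. No stereocentre is formed, and the base-stable enol ether is exposed only briefly to cold dilute acid.

Step 3
Reactants: 7 (2Z)-2-(benzyloxy)-3-[4-(benzyloxy)-3-methoxyphenyl]prop-2-enoic acid; 3 4-[(4-methoxybenzyl)oxy]-6-methyl-2H-pyran-2-one
Product: 10 6-{(3Z)-3-(benzyloxy)-4-[4-(benzyloxy)-3-methoxyphenyl]-2-oxobut-3-en-1-yl}-4-[(4-methoxybenzyl)oxy]-2H-pyran-2-one, via acyl imidazolide 8 (not isolated), via lithiated pyrone 9 (not isolated)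
Conditions: 7, CDI, THF, rt, Ar purge; 3 (1.3 equiv), LiN(SiMe3)2 (3.5 equiv), THF, −78 °C; then solution of 8, −78 to −40 °C; AcOH
Reagents that add atoms: none
Why: Lateral deprotonation of the 6-methyl group of a 4-alkoxy-2-pyrone gives a vinylogous ester enolate, which is C-acylated by the acyl imidazolide (crossed Claisen acylation). The extra base takes up the liberated imidazole and the more acidic keto pyrone product, which prevents a second acylation.

Step 4
Reactants: 10 6-{(3Z)-3-(benzyloxy)-4-[4-(benzyloxy)-3-methoxyphenyl]-2-oxobut-3-en-1-yl}-4-[(4-methoxybenzyl)oxy]-2H-pyran-2-one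
Product: 12 (2Z)-2-(benzyloxy)-3-[4-(benzyloxy)-3-methoxyphenyl]-1-{2,6-dihydroxy-4-[(4-methoxybenzyl)oxy]phenyl}prop-2-en-1-one, via ring-opened diketo ester 11 (not isolated)
Conditions: Mg(OCH2C6H4-4-OMe)2 (3 equiv, from n-Bu2Mg + 4-MeOC6H4CH2OH), THF/4-MeOC6H4CH2OH, 65 °C; cold 0.5 M HCl
Reagents that add atoms: none
Why: Proposed new method: the magnesium alkoxide first forms the chelated enolate of the keto pyrone and then adds to the lactone carbonyl (pyrone C2), opening the ring to diketo ester 11, in which ester carbon and chain remain cis across the former pyrone C3=C4 bond because that bond was endocyclic (CIP descriptor 2E, since the alkoxy group outranks the chain). The magnesium-bound carbanion at the methylene between the two ketones (future C4a) then attacks the ester carbonyl (future C5) in a Claisen acylation, 4-methoxybenzyl oxide leaves, and enolisation of the cyclohexadienone aromatises ring A. The closest known reaction type is the base-induced ring opening and Claisen cyclisation of 4-hydroxy-6-(2-oxoalkyl)-2-pyrones and 3,5,7-triketo esters to acylphloroglucinols with Mg(OMe)2; new here are the ether on the 4-oxygen and the α-alkoxy enone as acyl group. Ring A closes in the 6-exo-trig mode (6-enolexo-exo-trig for the β-diketonate). No stereocentre is formed and the Z enol ether of the side chain is not involved. The step needs Claisen folding to beat aldol folding, closure of a diketone oxygen onto the alkoxy-bearing carbon, and alkoxide exchange or conjugate addition: the enol ether at the future O7 removes the ester α-enolate that the aldol mode requires, the cis geometry holds carbanion and ester within reach, magnesium chelation keeps the diketonate C-nucleophilic, and the matching alkoxide makes exchange at the ester and at the vinylogous carbonate carbon degenerate. The two new hydroxyls are equivalent, so either can become O1.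

Step 5
Reactants: 12 (2Z)-2-(benzyloxy)-3-[4-(benzyloxy)-3-methoxyphenyl]-1-{2,6-dihydroxy-4-[(4-methoxybenzyl)oxy]phenyl}prop-2-en-1-one
Product: 13 3-(benzyloxy)-2-[4-(benzyloxy)-3-methoxyphenyl]-5-hydroxy-7-[(4-methoxybenzyl)oxy]-4H-chromen-4-one
Conditions: I2 (10 mol %), DMSO, 110 °C
Reagents that add atoms: none
Why: Iodine-mediated oxidative cyclisation of a 2'-hydroxychalcone to a flavone: oxa-Michael closure of ring C (6-endo-trig) is followed by loss of HI, which DMSO reoxidises to I2. The two ortho hydroxyls are equivalent, so one product results, and the remaining hydroxyl becomes the chelated 5-OH.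

Step 6
Reactants: 13 3-(benzyloxy)-2-[4-(benzyloxy)-3-methoxyphenyl]-5-hydroxy-7-[(4-methoxybenzyl)oxy]-4H-chromen-4-one
Product: 14 3-(benzyloxy)-2-[4-(benzyloxy)-3-methoxyphenyl]-5,7-dihydroxy-4H-chromen-4-one
Conditions: TFA, anisole (10 equiv), CH2Cl2, 0 °C
Reagents that add atoms: none
Why: SN1 acidolysis of the 4-methoxybenzyl aryl ether, the cation being trapped by anisole in a Friedel–Crafts alkylation. The unsubstituted benzyl ethers at O3 and O4' do not ionise under these conditions, and the acidic 7-hydroxychromone is a good leaving group.

Step 7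
Reactants: 14 3-(benzyloxy)-2-[4-(benzyloxy)-3-methoxyphenyl]-5,7-dihydroxy-4H-chromen-4-one
Product: 15 sodium 3-(benzyloxy)-2-[4-(benzyloxy)-3-methoxyphenyl]-5-hydroxy-4-oxo-4H-chromen-7-yl sulfate
Conditions: SO3·pyridine (3 equiv), pyridine, rt; aq NaHCO3; C18 silica
Reagents that add atoms: sulfur trioxide pyridine complex, O=S(=O)([O-])[n+]1ccccc1; sodium hydrogencarbonate, [Na+].OC([O-])=O
Why: O-sulfation of a phenol with a sulfur trioxide amine complex. The 7-OH is the only unhindered acidic hydroxyl, while the 5-OH is held in a hydrogen bond to the C4 carbonyl and should stay free. Hydrogencarbonate exchanges pyridinium for sodium.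

Step 8
Reactants: 15 sodium 3-(benzyloxy)-2-[4-(benzyloxy)-3-methoxyphenyl]-5-hydroxy-4-oxo-4H-chromen-7-yl sulfate
Product: 17 3,5-dihydroxy-2-(4-hydroxy-3-methoxyphenyl)-4-oxo-4H-chromen-7-yl hydrogen sulfate, via sodium salt 16 (not isolated)
Conditions: H2 (1 atm), 10% Pd/C, MeOH/THF, rt; filter; 1 M HCl (1 equiv), 0 °C; C18 silica, freeze-dry
Reagents that add atoms: none
Why: Catalytic hydrogenolysis of the aryl and the enol benzyl ether; the aryl sulfate monoester anion, the chromone C2=C3 bond and the methyl ether are inert to Pd/C at one atmosphere of H2. Cold acidification with one equivalent of HCl and reverse-phase desalting then set free the hydrogen sulfate.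

## Compound list

1 | 4-hydroxy-6-methyl-2H-pyran-2-one (triacetic acid lactone) | Cc1cc(O)cc(=O)o1 | starting material
2 | 4-methoxybenzyl chloride | COc1ccc(CCl)cc1 | starting material
3 | 4-[(4-methoxybenzyl)oxy]-6-methyl-2H-pyran-2-one | Cc1cc(OCc2ccc(OC)cc2)cc(=O)o1 | intermediate
4 | 4-(benzyloxy)-3-methoxybenzaldehyde | COc1cc(C=O)ccc1OCc1ccccc1 | starting material
5 | methyl 2-(benzyloxy)acetate | COC(=O)COCc1ccccc1 | starting material
6 | methyl (2Z)-2-(benzyloxy)-3-[4-(benzyloxy)-3-methoxyphenyl]prop-2-enoate | COC(=O)/C(OCc1ccccc1)=C/c1ccc(OCc2ccccc2)c(OC)c1 | intermediate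
7 | (2Z)-2-(benzyloxy)-3-[4-(benzyloxy)-3-methoxyphenyl]prop-2-enoic acid | OC(=O)/C(OCc1ccccc1)=C/c1ccc(OCc2ccccc2)c(OC)c1 | intermediate
8 | (2Z)-2-(benzyloxy)-3-[4-(benzyloxy)-3-methoxyphenyl]-1-(1H-imidazol-1-yl)prop-2-en-1-one | O=C(/C(OCc1ccccc1)=C/c1ccc(OCc2ccccc2)c(OC)c1)n1ccnc1 | intermediate
9 | ({4-[(4-methoxybenzyl)oxy]-2-oxo-2H-pyran-6-yl}methyl)lithium | [Li]Cc1cc(OCc2ccc(OC)cc2)cc(=O)o1 | intermediate
10 | 6-{(3Z)-3-(benzyloxy)-4-[4-(benzyloxy)-3-methoxyphenyl]-2-oxobut-3-en-1-yl}-4-[(4-methoxybenzyl)oxy]-2H-pyran-2-one | O=c1cc(OCc2ccc(OC)cc2)cc(CC(=O)/C(OCc2ccccc2)=C/c2ccc(OCc3ccccc3)c(OC)c2)o1 | intermediate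
11 | 4-methoxybenzyl (2E,8Z)-8-(benzyloxy)-9-[4-(benzyloxy)-3-methoxyphenyl]-3-[(4-methoxybenzyl)oxy]-5,7-dioxonona-2,8-dienoate | COc1ccc(COC(=O)/C=C(OCc2ccc(OC)cc2)\CC(=O)CC(=O)/C(OCc2ccccc2)=C/c2ccc(OCc3ccccc3)c(OC)c2)cc1 | intermediate
12 | (2Z)-2-(benzyloxy)-3-[4-(benzyloxy)-3-methoxyphenyl]-1-{2,6-dihydroxy-4-[(4-methoxybenzyl)oxy]phenyl}prop-2-en-1-one | COc1ccc(COc2cc(O)c(C(=O)/C(OCc3ccccc3)=C/c3ccc(OCc4ccccc4)c(OC)c3)c(O)c2)cc1 | intermediate
13 | 3-(benzyloxy)-2-[4-(benzyloxy)-3-methoxyphenyl]-5-hydroxy-7-[(4-methoxybenzyl)oxy]-4H-chromen-4-one | COc1ccc(COc2cc(O)c3c(=O)c(OCc4ccccc4)c(-c4ccc(OCc5ccccc5)c(OC)c4)oc3c2)cc1 | intermediate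
14 | 3-(benzyloxy)-2-[4-(benzyloxy)-3-methoxyphenyl]-5,7-dihydroxy-4H-chromen-4-one | Oc1cc(O)c2c(=O)c(OCc3ccccc3)c(-c3ccc(OCc4ccccc4)c(OC)c3)oc2c1 | intermediate
15 | sodium 3-(benzyloxy)-2-[4-(benzyloxy)-3-methoxyphenyl]-5-hydroxy-4-oxo-4H-chromen-7-yl sulfate | [Na+].COc1cc(-c2oc3cc(OS(=O)(=O)[O-])cc(O)c3c(=O)c2OCc2ccccc2)ccc1OCc1ccccc1 | intermediate
16 | sodium 3,5-dihydroxy-2-(4-hydroxy-3-methoxyphenyl)-4-oxo-4H-chromen-7-yl sulfate | [Na+].COc1cc(-c2oc3cc(OS(=O)(=O)[O-])cc(O)c3c(=O)c2O)ccc1O | intermediate
17 | 3,5-dihydroxy-2-(4-hydroxy-3-methoxyphenyl)-4-oxo-4H-chromen-7-yl hydrogen sulfate | COc1cc(-c2oc3cc(OS(=O)(=O)O)cc(O)c3c(=O)c2O)ccc1O | target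

## Step count and least certain steps

Total step count: 8. Longest linear sequence: 7 steps (step 1 or step 2, then steps 3 to 8).

**Step 4 (key step, proposed new method).**
- The keto pyrone may sit as a delocalised magnesium enolate that resists addition at the lactone carbonyl.
- After opening, the chain may reclose to the pyrone, or a diketone oxygen may close onto the alkoxy-bearing carbon with loss of the ether.
- The alkoxide may add reversibly to the enone and erode the side chain.
- All three follow from the low electrophilicity of a β-alkoxy acrylate ester.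
- Fallback by known chemistry, setting out from 10: TFA with anisole in CH2Cl2 removes the acid-labile 4-methoxybenzyl group from the pyrone oxygen to give 6-{(3Z)-3-(benzyloxy)-4-[4-(benzyloxy)-3-methoxyphenyl]-2-oxobut-3-en-1-yl}-4-hydroxy-2H-pyran-2-one F1. This is a 4-hydroxy-6-(2-oxoalkyl)-2-pyrone of the established class, and Mg(OMe)2 in refluxing MeOH should open it and fold it by Claisen acylation to (2Z)-2-(benzyloxy)-3-[4-(benzyloxy)-3-methoxyphenyl]-1-(2,4,6-trihydroxyphenyl)prop-2-en-1-one F2. I2 in DMSO, as in step 5, then closes ring C and returns to the route at 14. In this variant O7 is told from O5 only by the chelation of the 5-OH at the sulfation stage, and the Claisen-versus-aldol choice rests on the magnesium counter-ion alone.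

**Step 3.**
- Proton transfer from the product or from imidazole to carbanion 9 may stall the acylation.
- Conjugate addition of 9 to the β-aryl enoyl imidazolide may compete with attack at the carbonyl.
- Metalation at the ring position C3 of the pyrone may occur.
- Fallback, setting out from 7: amide coupling (EDC·HCl, MeNHOMe·HCl, Et3N, CH2Cl2) gives the Weinreb amide (2Z)-2-(benzyloxy)-3-[4-(benzyloxy)-3-methoxyphenyl]-N-methoxy-N-methylprop-2-enamide F3. i-Bu2AlH in THF at −78 °C reduces it to (2Z)-2-(benzyloxy)-3-[4-(benzyloxy)-3-methoxyphenyl]prop-2-enal F4. Carbanion 9, made from 3 with LiN(SiMe3)2, adds 1,2 to F4 to give racemic 6-{(3Z)-3-(benzyloxy)-4-[4-(benzyloxy)-3-methoxyphenyl]-2-hydroxybut-3-en-1-yl}-4-[(4-methoxybenzyl)oxy]-2H-pyran-2-one F5. Dess–Martin periodinane oxidises F5, returning to the route at 10. The aldol addition is irreversible and not complicated by product acidity.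

**Step 5.**
- HI formed in the reaction may cleave the 4-methoxybenzyl ether early; this is harmless, since the product is then 14.
- The activated ring A may be iodinated.
- The enol benzyl ether at O3 may be lost under the hot, mildly acidic conditions.
- Fallback, setting out from 12: NaOAc in refluxing EtOH closes ring C by oxa-Michael addition to racemic 3-(benzyloxy)-2-[4-(benzyloxy)-3-methoxyphenyl]-5-hydroxy-7-[(4-methoxybenzyl)oxy]-2,3-dihydro-4H-chromen-4-one F6, as a cis/trans mixture. Dehydrogenation with DDQ in dry dioxane at reflux returns to the route at 13. Any material that loses the 4-methoxybenzyl group is 14 and rejoins one step later.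

**Step 2.**
- Addition of the ester enolate to the electron-rich aldehyde may be slow relative to self-condensation of 5.
- Elimination may stop at the aldol stage or give a mixture of double-bond isomers.
- Fallback, setting out from 4 and 5: LiN(i-Pr)2 in THF at −78 °C gives the aldol adduct methyl 2-(benzyloxy)-3-[4-(benzyloxy)-3-methoxyphenyl]-3-hydroxypropanoate F7 as a mixture of diastereomers. MsCl and Et3N convert it into methyl 2-(benzyloxy)-3-[4-(benzyloxy)-3-methoxyphenyl]-3-[(methylsulfonyl)oxy]propanoate F8. DBU eliminates F8 to ester 6, which is isolated here, and LiOH in THF/water returns to the route at 7.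

**Step 1.**
- The ambident pyronate may be alkylated at C3 or at the lactone carbonyl oxygen by the soft benzylic chloride.
- Fallback, setting out from 1: Mitsunobu etherification with 4-methoxybenzyl alcohol, PPh3 and DIAD in THF activates the alcohol instead of relying on the ambident anion, and arrives directly at 3. No new compound arises (entry F0).

## Further compounds

F1 | step 4 | 6-{(3Z)-3-(benzyloxy)-4-[4-(benzyloxy)-3-methoxyphenyl]-2-oxobut-3-en-1-yl}-4-hydroxy-2H-pyran-2-one | O=c1cc(O)cc(CC(=O)/C(OCc2ccccc2)=C/c2ccc(OCc3ccccc3)c(OC)c2)o1
F2 | step 4 | (2Z)-2-(benzyloxy)-3-[4-(benzyloxy)-3-methoxyphenyl]-1-(2,4,6-trihydroxyphenyl)prop-2-en-1-one | Oc1cc(O)c(C(=O)/C(OCc2ccccc2)=C/c2ccc(OCc3ccccc3)c(OC)c2)c(O)c1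
F3 | step 3 | (2Z)-2-(benzyloxy)-3-[4-(benzyloxy)-3-methoxyphenyl]-N-methoxy-N-methylprop-2-enamide | CON(C)C(=O)/C(OCc1ccccc1)=C/c1ccc(OCc2ccccc2)c(OC)c1
F4 | step 3 | (2Z)-2-(benzyloxy)-3-[4-(benzyloxy)-3-methoxyphenyl]prop-2-enal | O=C/C(OCc1ccccc1)=C/c1ccc(OCc2ccccc2)c(OC)c1
F5 | step 3 | 6-{(3Z)-3-(benzyloxy)-4-[4-(benzyloxy)-3-methoxyphenyl]-2-hydroxybut-3-en-1-yl}-4-[(4-methoxybenzyl)oxy]-2H-pyran-2-one (racemic) | O=c1cc(OCc2ccc(OC)cc2)cc(CC(O)/C(OCc2ccccc2)=C/c2ccc(OCc3ccccc3)c(OC)c2)o1
F6 | step 5 | 3-(benzyloxy)-2-[4-(benzyloxy)-3-methoxyphenyl]-5-hydroxy-7-[(4-methoxybenzyl)oxy]-2,3-dihydro-4H-chromen-4-one (racemic, cis/trans mixture) | COc1ccc(COc2cc(O)c3c(c2)OC(c2ccc(OCc4ccccc4)c(OC)c2)C(OCc2ccccc2)C3=O)cc1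
F7 | step 2 | methyl 2-(benzyloxy)-3-[4-(benzyloxy)-3-methoxyphenyl]-3-hydroxypropanoate (racemic, mixture of diastereomers) | COC(=O)C(OCc1ccccc1)C(O)c1ccc(OCc2ccccc2)c(OC)c1
F8 | step 2 | methyl 2-(benzyloxy)-3-[4-(benzyloxy)-3-methoxyphenyl]-3-[(methylsulfonyl)oxy]propanoate (racemic, mixture of diastereomers) | COC(=O)C(OCc1ccccc1)C(OS(C)(=O)=O)c1ccc(OCc2ccccc2)c(OC)c1
F0 | step 1 | none | none
A1 | alternative 1 | 4-formyl-3,5-dihydroxyphenyl neopentyl sulfate | CC(C)(C)COS(=O)(=O)Oc1cc(O)c(C=O)c(O)c1
A2 | alternative 1 | triisopropyl[(2-{3-methoxy-4-[(triisopropylsilyl)oxy]phenyl}ethynyl)oxy]silane | COc1cc(C#CO[Si](C(C)C)(C(C)C)C(C)C)ccc1O[Si](C(C)C)(C(C)C)C(C)C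
A3 | alternative 1 | 5-hydroxy-2-[3-methoxy-4-(triisopropylsilyloxy)phenyl]-4-oxo-3-(triisopropylsilyloxy)-4H-chromen-7-yl neopentyl sulfate | COc1cc(-c2oc3cc(OS(=O)(=O)OCC(C)(C)C)cc(O)c3c(=O)c2O[Si](C(C)C)(C(C)C)C(C)C)ccc1O[Si](C(C)C)(C(C)C)C(C)C
A4 | alternative 2 | 2-(benzyloxy)-3-[4-(benzyloxy)-3-methoxyphenyl]-1-[2,6-difluoro-4-(methoxymethoxy)phenyl]propane-1,3-dione | COCOc1cc(F)c(C(=O)C(OCc2ccccc2)C(=O)c2ccc(OCc3ccccc3)c(OC)c2)c(F)c1
A5 | alternative 2 | 3-(benzyloxy)-2-(4-benzyloxy-3-methoxyphenyl)-5-fluoro-7-(methoxymethoxy)-4H-chromen-4-one | COCOc1cc(F)c2c(=O)c(OCc3ccccc3)c(-c3ccc(OCc4ccccc4)c(OC)c3)oc2c1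
A6 | alternative 3 | sodium 3,5-dihydroxy-4-[3-(4-hydroxy-3-methoxyphenyl)-2-oxopropanoyl]phenyl sulfate | [Na+].COc1cc(CC(=O)C(=O)c2c(O)cc(OS(=O)(=O)[O-])cc2O)ccc1O
A7 | alternative 3 | sodium salt of the target | [Na+].COc1cc(-c2oc3cc(OS(=O)(=O)[O-])cc(O)c3c(=O)c2O)ccc1O
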